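**Retrosynthetic overview**
- Feature: C2 of ring C is bonded to both O1 and ring B (2,6-dimethoxyphenyl). Cutting C2–C3 turns C2 into the OCH2 of a benzyl aryl ether, whose C–H bonds are activated twice (next to oxygen, benzylic) and lie 1,6 to C3.
- Key disconnection C2–C3: ring C comes from a terminal α-diazoketone (C3/C4) by enantioselective rhodium-carbenoid C–H insertion. This step makes the only new ring and the only stereocentre.
- The diazoketone comes from the methyl ketone by diazo transfer. The O1–CH2 bond comes from a phenol and 2,6-dimethoxybenzyl alcohol by a Mitsunobu reaction.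
- The ring A pattern (5-OH, 7,8-dimethoxy) comes from 3,4,5-trimethoxyphenol by C-acetylation, chelation-directed demethylation, and silylation of the less hindered hydroxyl. The hydroxyl next to a methoxy group is thereby left to become O1.
- Rings A and B are bought. Ring C is the only ring formed (step 6), and the last step frees the C5 phenol.

Key step: step 6

Assumption: the sense of induction of Rh2(PTTL)4 on this substrate cannot be predicted with certainty. The route is written for whichever of the two equally accessible ligand series gives 2S, as judged by the configuration check on 9.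

**Step 1**
Reactants: 1 3,4,5-trimethoxyphenol
Product: 2 1-(6-hydroxy-2,3,4-trimethoxyphenyl)ethan-1-one
Conditions: AcOH, BF3·OEt2 (excess), 85 °C; then H2O
Reagents that add atoms: acetic acid, CC(=O)O
Why: Friedel–Crafts acylation (O-acetylation followed by a Fries-type shift) of a very electron-rich phenol whose para position is blocked and whose two ortho positions are equivalent, so only one C-acetyl isomer can form.

**Step 2**
Reactants: 2 1-(6-hydroxy-2,3,4-trimethoxyphenyl)ethan-1-one
Product: 3 1-(2,6-dihydroxy-3,4-dimethoxyphenyl)ethan-1-one
Conditions: BCl3 (2.2 equiv), CH2Cl2, −78 to 0 °C; then H2O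
Reagents that add atoms: none
Why: Chelation-directed Lewis-acid ether cleavage, in which boron held at the ketone oxygen reaches only the C2 methoxy group and chloride removes its methyl by SN2, while the unchelated C3 and C4 methyl ethers should survive limited reagent at low temperature.

**Step 3**
Reactants: 3 1-(2,6-dihydroxy-3,4-dimethoxyphenyl)ethan-1-one
Product: 4 1-[2-hydroxy-3,4-dimethoxy-6-(triisopropylsilyloxy)phenyl]ethan-1-one
Conditions: iPr3SiCl (1.05 equiv), imidazole, DMF, 0 °C to rt
Reagents that add atoms: triisopropylsilyl chloride, CC(C)[Si](Cl)(C(C)C)C(C)C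
Why: Sterically controlled monosilylation, since the C6 hydroxyl has only H-5 beside it whereas the C2 hydroxyl is wedged between the acetyl and C3 methoxy groups, and after the first silylation the remaining hydroxyl is locked in a hydrogen bond to the ketone.

**Step 4**
Reactants: 4 1-[2-hydroxy-3,4-dimethoxy-6-(triisopropylsilyloxy)phenyl]ethan-1-one; 5 2,6-dimethoxybenzyl alcohol
Product: 6 1-[2-(2,6-dimethoxybenzyloxy)-3,4-dimethoxy-6-(triisopropylsilyloxy)phenyl]ethan-1-one
Conditions: PPh3, DIAD, toluene, 0 °C to rt (chromatography on Et3N-washed silica)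
Reagents that add atoms: none
Why: Mitsunobu etherification, which activates the primary benzylic alcohol as its alkoxyphosphonium salt under neutral conditions, so the acidic ortho-acyl phenol is O-alkylated without an unstable benzyl halide or a base that would endanger the aryl silyl ether.

**Step 5**
Reactants: 6 1-[2-(2,6-dimethoxybenzyloxy)-3,4-dimethoxy-6-(triisopropylsilyloxy)phenyl]ethan-1-one
Product: 8 2-diazo-1-[2-(2,6-dimethoxybenzyloxy)-3,4-dimethoxy-6-(triisopropylsilyloxy)phenyl]ethan-1-one, via trifluoroacetyl diketone 7 (not isolated)
Conditions: LiN(SiMe3)2, THF, −78 °C; CF3CO2CH2CF3, −78 °C; AcOH quench; then 4-AcNHC6H4SO2N3, Et3N, H2O (1 equiv), MeCN, rt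
Reagents that add atoms: 4-acetamidobenzenesulfonyl azide, CC(=O)Nc1ccc(cc1)S(=O)(=O)N=[N+]=[N-] (the two diazo nitrogens of 8); 2,2,2-trifluoroethyl trifluoroacetate, FC(F)(F)COC(=O)C(F)(F)F (the trifluoroacetyl group of 7 only)
Why: Detrifluoroacetylative diazo transfer (a Regitz-type transfer onto an activated ketone), in which the only possible enolate is C-trifluoroacetylated, the acidic diketone 7 accepts the diazo group from the sulfonyl azide, and the trifluoroacetyl group leaves on the sulfonamide nitrogen under mild base that spares the silyl and benzyl ethers.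

**Step 6**
Reactants: 8 2-diazo-1-[2-(2,6-dimethoxybenzyloxy)-3,4-dimethoxy-6-(triisopropylsilyloxy)phenyl]ethan-1-one
Product: 9 (2S)-2-(2,6-dimethoxyphenyl)-7,8-dimethoxy-5-(triisopropylsilyloxy)chroman-4-one
Conditions: Rh2(PTTL)4 (dirhodium tetrakis[N-phthaloyl-tert-leucinate], 2 mol %, the antipode that furnishes 2S), 4 Å MS, CH2Cl2, 0 °C, slow addition of 8
Reagents that add atoms: none
Why: Diazoketone 8 binds through C3 to an axial site of the dirhodium core (both metals divalent), loses N2 and becomes an electrophilic acyl carbenoid, whose empty orbital at C3 overlaps with one σ C–H bond of the OCH2 group so that hydrogen moves to C3 while C2–C3 forms in one asynchronous three-centre event with retention at C2, after which the catalyst is released. The closest known reaction type is the asymmetric C–H insertion of ortho-alkoxyaryl diazoketones next to the ether oxygen under chiral dirhodium carboxylates, which delivers 2-substituted chroman-4-ones. Ring C closes in the 1,6 mode through the six-membered array C3–C4–C4a–C8a–O1–C2, because the normally preferred 1,5 partner is O1, which bears no hydrogen. C2 is controlled by the catalyst alone: the four phthalimide walls of the tert-leucinate ligands fix the orientation of the carbenoid and should expose it to the pro-S hydrogen, and replacing that hydrogen by C3 with retention gives 2S. The step needs insertion to win over attack of an ether oxygen on the carbenoid and over reaction at any other site, and the substrate helps because the positive charge growing at C2 is shared by O1 and ring B, O1 is screened by the C8 methoxy group and the ketone, the C5 oxygen carries a bulky silicon with no C–H next to oxygen, both ortho carbons of ring B are blocked against aromatic attack, and the C8 methoxy group is meta to the ketone and cannot reach C3. Slow addition keeps the diazoketone dilute and suppresses carbene dimerisation, and the sieves exclude O–H insertion of water.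

**Step 7**
Reactants: 9 (2S)-2-(2,6-dimethoxyphenyl)-7,8-dimethoxy-5-(triisopropylsilyloxy)chroman-4-one
Product: 10 (2S)-5-hydroxy-7,8,2',6'-tetramethoxyflavanone
Conditions: Bu4NF/AcOH (1:1, 1.2 equiv), THF, 0 °C
Reagents that add atoms: none
Why: Fluoride-induced cleavage of an aryl silyl ether, buffered by acetic acid so that the released phenoxide is protonated at once and the medium stays too weakly basic for C3 enolisation and retro-oxa-Michael opening, while strong acid, which could ionise the C2–O1 bond next to ring B, is avoided and C2 stays intact.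

**Compound list**
1 | 3,4,5-trimethoxyphenol | COc1cc(O)cc(OC)c1OC | starting material
2 | 1-(6-hydroxy-2,3,4-trimethoxyphenyl)ethan-1-one | CC(=O)c1c(O)cc(OC)c(OC)c1OC | intermediate
3 | 1-(2,6-dihydroxy-3,4-dimethoxyphenyl)ethan-1-one | CC(=O)c1c(O)cc(OC)c(OC)c1O | intermediate
4 | 1-[2-hydroxy-3,4-dimethoxy-6-(triisopropylsilyloxy)phenyl]ethan-1-one | CC(=O)c1c(O[Si](C(C)C)(C(C)C)C(C)C)cc(OC)c(OC)c1O | intermediate
5 | 2,6-dimethoxybenzyl alcohol | COc1cccc(OC)c1CO | starting material
6 | 1-[2-(2,6-dimethoxybenzyloxy)-3,4-dimethoxy-6-(triisopropylsilyloxy)phenyl]ethan-1-one | CC(=O)c1c(O[Si](C(C)C)(C(C)C)C(C)C)cc(OC)c(OC)c1OCc1c(OC)cccc1OC | intermediate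
7 | 4,4,4-trifluoro-1-[2-(2,6-dimethoxybenzyloxy)-3,4-dimethoxy-6-(triisopropylsilyloxy)phenyl]butane-1,3-dione (not isolated) | O=C(CC(=O)C(F)(F)F)c1c(O[Si](C(C)C)(C(C)C)C(C)C)cc(OC)c(OC)c1OCc1c(OC)cccc1OC | intermediate
8 | 2-diazo-1-[2-(2,6-dimethoxybenzyloxy)-3,4-dimethoxy-6-(triisopropylsilyloxy)phenyl]ethan-1-one | [N-]=[N+]=CC(=O)c1c(O[Si](C(C)C)(C(C)C)C(C)C)cc(OC)c(OC)c1OCc1c(OC)cccc1OC | intermediate
9 | (2S)-2-(2,6-dimethoxyphenyl)-7,8-dimethoxy-5-(triisopropylsilyloxy)chroman-4-one | COc1cc(O[Si](C(C)C)(C(C)C)C(C)C)c2c(c1OC)O[C@H](c1c(OC)cccc1OC)CC2=O | intermediate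
10 | (2S)-5-hydroxy-7,8,2',6'-tetramethoxyflavanone | COc1cc(O)c2c(c1OC)O[C@H](c1c(OC)cccc1OC)CC2=O | target

Total step count: 7
Longest linear sequence: 7 steps (1 to 10); 5 is bought.

**Steps most likely to fail**

Step 6.
- What may go wrong: a lone pair of O1 may attack the carbenoid and the very stabilised benzyl group may then shift from oxygen to carbon (ylide path). Hydride transfer from C2 may go to completion, followed by closure through the enolate oxygen instead of C3. The catalyst may also discriminate poorly between the two enantiotopic hydrogens.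
- Fallback: it sets out from phenol 4 and comes back at 9, replacing asymmetric catalysis by ring closure at O1–C2 and resolution.
- Phenol 4 is condensed with commercial 2,6-dimethoxybenzaldehyde in an amine-mediated Claisen–Schmidt reaction (pyrrolidine, EtOH, 50 °C) to give the 2'-hydroxychalcone F1.
- On warming with NaOAc in EtOH, F1 should close by oxa-Michael addition to the racemic silyl flavanone F2. This closure is favoured because the two ortho substituents twist the ketone out of conjugation.
- Preparative HPLC on a cellulose carbamate chiral phase then separates 9 from the (2R)-enantiomer F3.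
- F3 is returned to the NaOAc equilibrium, where it racemises through the chalcone, and is recycled.

Step 4.
- What may go wrong: the hindered, hydrogen-bonded phenol may react slowly. The alkoxyphosphonium salt of the very electron-rich alcohol may ionise early, and the resulting cation may be captured at the free carbon of ring A or by the hydrazide nitrogen.
- Fallback: it sets out from alcohol 5 (with phenol 4) and comes back at 6, replacing the redox condensation by a preformed electrophile.
- Alcohol 5 is converted with SOCl2 in CH2Cl2 at 0 °C into 2,6-dimethoxybenzyl chloride F4, which is used at once.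
- Phenol 4 is then alkylated with F4 under Williamson conditions (Cs2CO3, catalytic Bu4NI, dry MeCN, rt) to give 6. Water is strictly excluded to protect the aryl silyl ether.

Step 5.
- What may go wrong: the silyl group may migrate from the phenol oxygen to the neighbouring lithium enolate oxygen before acylation, or the crowded enolate may be trifluoroacetylated incompletely.
- Fallback: it sets out from ketone 6 and comes back at 8, avoiding a free enolate altogether.
- Soft enolisation (Me3SiOTf, Et3N, CH2Cl2, 0 °C) gives the trimethylsilyl enol ether F5.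
- One equivalent of NBS in THF at −78 °C converts F5 into the α-bromoketone F6 before either electron-rich arene can react.
- Treating F6 with N,N'-ditosylhydrazine and DBU in THF at 0 °C gives 8 by N-alkylation and twofold loss of sulfinate.

**Further compounds**
F1 | step 6 | (E)-3-(2,6-dimethoxyphenyl)-1-[2-hydroxy-3,4-dimethoxy-6-(triisopropylsilyloxy)phenyl]prop-2-en-1-one | COc1cccc(OC)c1/C=C/C(=O)c1c(O)c(OC)c(OC)cc1O[Si](C(C)C)(C(C)C)C(C)C
F2 | step 6 | racemic 2-(2,6-dimethoxyphenyl)-7,8-dimethoxy-5-(triisopropylsilyloxy)chroman-4-one | COc1cc(O[Si](C(C)C)(C(C)C)C(C)C)c2c(c1OC)OC(c1c(OC)cccc1OC)CC2=O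
F3 | step 6 | (2R)-2-(2,6-dimethoxyphenyl)-7,8-dimethoxy-5-(triisopropylsilyloxy)chroman-4-one | COc1cc(O[Si](C(C)C)(C(C)C)C(C)C)c2c(c1OC)O[C@@H](c1c(OC)cccc1OC)CC2=O
F4 | step 4 | 2,6-dimethoxybenzyl chloride | COc1cccc(OC)c1CCl
F5 | step 5 | 1-[2-(2,6-dimethoxybenzyloxy)-3,4-dimethoxy-6-(triisopropylsilyloxy)phenyl]-1-(trimethylsilyloxy)ethene | C=C(O[Si](C)(C)C)c1c(O[Si](C(C)C)(C(C)C)C(C)C)cc(OC)c(OC)c1OCc1c(OC)cccc1OC
F6 | step 5 | 2-bromo-1-[2-(2,6-dimethoxybenzyloxy)-3,4-dimethoxy-6-(triisopropylsilyloxy)phenyl]ethan-1-one | BrCC(=O)c1c(O[Si](C(C)C)(C(C)C)C(C)C)cc(OC)c(OC)c1OCc1c(OC)cccc1OC
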